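(The runs are simulated with constants of no real substance.)

You cannot read an order in enzyme off Tuesday's run: no run changes its charge. So the number has to be built by hand.

common to all: starting material 20 mM
- Tuesday's: enzyme 2 µM; impurity 1 µM; the very flask that is asked about, followed so far
- flask: enzyme 2.0 µM; impurity 1.0 µM

Tuesday's run (percent of the starting material charged)

| time / s | target / % | starting material / % |
|---|---|---|
| 10.0 | 3.2 | 97.2 |
| 15.0 | 4.2 | 95.9 |
| 20.0 | 5.6 | 94.5 |
| 30.0 | 8.2 | 91.7 |
| 40.0 | 11.0 | 89.9 |
| 50.0 | 12.4 | 87.3 |

(standard deviation of a reading: 0.3 percentage points)

- in percentages every species weighs as the starting material in it: one resting dimer counts as two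
- what may be going on: starting material + enzyme <-> complex; complex -> enzyme + target; 2 complex <-> resting dimer; enzyme + impurity -> spent catalyst
- no earlier run changes the charge of enzyme; that part of a forecast is a guess

* factor on the rate of making target when 5.0% of the starting material are converted if enzyme is charged twice over
* factor on the rate when 5.0% of the starting material are converted if enzyme is charged at 10 µM instead

My chain starts from the charge. Impurity takes enzyme one for one, so what counts is the working enzyme, the enzyme charged less the impurity charged: 1.00 µM. If the rate follows working enzyme, the two factors are 3.00 and 9.00. If resting dimer holds most of it, the rate goes as the square root, giving 1.73 and 3.00. I join the two ends by their geometric mean and commit to 2.28 and 5.20, though that mean is a guess.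

The weak link is whether capture is over at 5.0% conversion. In Tuesday's readings, target climbs at 0.0453 mM s⁻¹ from 20.0 s to 50.0 s, and that line extrapolates back to 1.07% at zero time. If the early rate stood at twice the late one, this surplus means a capture time constant of 4.71 s. The line reaches 5.0% at 17.4 s, longer than that time constant, which by this estimate leaves 2.49% of the impurity, so I keep the link.

The forecast says 2.5 and 6, both higher than mine: “I therefore hedge between them”.

The flask gives 2.25 and 4.65.

    starting material + enzyme ⇌ complex (K = 380 L mol⁻¹, k = 1.50 × 10⁵ L mol⁻¹ s⁻¹)
    complex → enzyme + target (k = 72.0 s⁻¹)
    2 complex ⇌ resting dimer, settled at all times (K = 2.70 × 10⁵ L mol⁻¹)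
    enzyme + impurity → spent catalyst (k = 1.50 × 10⁶ L mol⁻¹ s⁻¹)

With starting material and impurity as charged, free enzyme takes up starting material at 1.8 × 10⁵ min⁻¹, far faster than it meets impurity, at 90 min⁻¹. Even so, in the flask at 0.293 min spent catalyst is 48.2% of the catalyst, leaving 1.04 µM unspent against the working enzyme of 1.00 µM. With 10 µM charged, spent catalyst at the same conversion is 9.63% of the catalyst, leaving 9.04 µM unspent against a working enzyme of 9.00 µM.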